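**Assumption:** (–)-andrographolide (bulk extract of Andrographis paniculata, sold at multigram scale) is taken as the commercial starting material; labdane numbering is used (ring A = C1–C5, C10; ring B = C5–C10; C17 = exocyclic CH2; C11–C16 = side chain and lactone; C18 and C19 on C4; C20 = methyl on C10).

## Retrosynthetic overview

1. Target 7 ⇒ enone 5: the C7–H bond comes from substrate-controlled axial hydride delivery (sets 7R); both acetates come off in the same flask.
2. Enone 5 ⇒ butenolide 3: the C7–O bond is made by anodic, selenium-catalysed allylic C–H oxidation next to the C8=C17 methylene (ene reaction, then [2,3] shift, so the alkene stays exocyclic).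
3. 3 ⇒ 2 ⇒ 1: SN2′ hydride displacement of the 14-acetate moves the side-chain alkene into the lactone to give the butenolide.
4. No ring is built: the trans-decalin (rings A and B) and the lactone ring come intact from andrographolide with C3, C4, C5, C9 and C10 in place. C14 is erased and C7 is the only centre made.

## Route

**Step 1**
Reactants: 1 (–)-andrographolide
Product: 2 3,14,19-tri-O-acetylandrographolide
Conditions: Ac2O (6 equiv), pyridine, 0 °C → rt, 16 h
Reagents that add atoms: acetic anhydride, CC(=O)OC(C)=O
Why: Pyridine-promoted O-acylation (esterification) of all three hydroxyls turns the allylic 14-OH into a leaving group and masks 3-OH and 19-OH, and keeping the mixture at or below room temperature avoids elimination to the 11,12-didehydro diene, so no stereocentre is touched.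

**Step 2**
Reactants: 2 3,14,19-tri-O-acetylandrographolide
Product: 3 3,19-di-O-acetyl-14-deoxyandrographolide
Conditions: NaBH4 (1.0 equiv), THF/i-PrOH 4:1, –20 → 0 °C, 30 min
Reagents that add atoms: none
Why: SN2′ hydride reduction (conjugate addition then E1cB elimination, as in the borohydride reduction of Morita–Baylis–Hillman acetates), in which hydride adds to C12 of the α-alkylidene lactone and the enolate expels the 14-acetate, moving the alkene into the ring as the butenolide and deleting the C14 stereocentre while the isolated C8=C17 alkene and the 3,19-acetates do not react at this temperature.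

**Step 3**
Reactants: 3 3,19-di-O-acetyl-14-deoxyandrographolide
Product: 5 3,19-di-O-acetyl-7-oxo-14-deoxyandrographolide, via 7S-hydroxy diacetate 4 (not isolated)
Conditions: (PhSe)2 (10 mol %), H2O (10 equiv), n-Bu4NBF4 (0.1 M), MeCN/HFIP 9:1, 50 °C; undivided cell, graphite-felt anode, Pt cathode, 5 mA constant current, 4.5 F/mol
Reagents that add atoms: water, O
Why: Proposed new method: anodic oxidation of (PhSe)2 in wet MeCN/HFIP should give benzeneseleninic acid (tetravalent selenium), which engages the electron-rich 1,1-disubstituted C8=C17 alkene in an ene reaction (Se to C17, H taken from the ring CH2 at C7) followed by a [2,3]-sigmatropic shift that returns oxygen to C7 and restores the exocyclic alkene (axial delivery, giving the 7S alcohol 4 on the face opposite the C10 methyl), after which 4 is oxidised on to ketone 5 through its seleninate ester by syn-elimination, the divalent selenium by-product being re-oxidised at the anode while protons are reduced to H2 at Pt, so that water is the oxygen source and neither peroxide nor hypervalent iodine is present, the electron-poor butenolide and the acetates being inert to electrophilic selenium; the closest known reaction types are SeO2/t-BuOOH allylic hydroxylation, seleninic-acid-catalysed allylic oxidation to enones with iodoxybenzene, and anodic diselenide-catalysed oxyselenenylation–deselenenylation.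

**Step 4**
Reactants: 5 3,19-di-O-acetyl-7-oxo-14-deoxyandrographolide
Product: 7 (7R)-7-hydroxy-14-deoxyandrographolide, via 7R-hydroxy diacetate 6 (not isolated)
Conditions: NaBH4 (1.0 equiv), CeCl3·7H2O (1.0 equiv), MeOH, –40 → 0 °C, 30 min; then K2CO3 (3.0 equiv), 0 °C → rt, 3 h
Reagents that add atoms: none
Why: Luche reduction, in which the cerium-activated borohydride adds 1,2 to the α-methylene ketone and axially, from the face of H5 and H9 opposite the axial C10 methyl, so the new 7-OH is equatorial, cis to C20 and 7R, with the butenolide and esters untouched, and once the hydride is spent (base is added only then, so the enone never meets methoxide) K2CO3-mediated methanolysis (transesterification) removes both acetates.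

## Compound list

1 | (–)-andrographolide: (3E,4S)-3-{2-[(1R,4aS,5R,6R,8aS)-6-hydroxy-5-(hydroxymethyl)-5,8a-dimethyl-2-methylidenedecahydronaphthalen-1-yl]ethylidene}-4-hydroxyoxolan-2-one | C=C1CC[C@@H]2[C@](C)(CO)[C@H](O)CC[C@@]2(C)[C@@H]1C/C=C1/C(=O)OC[C@H]1O | starting material
2 | 3,14,19-tri-O-acetylandrographolide (all centres as in 1; 12E) | C=C1CC[C@@H]2[C@](C)(COC(C)=O)[C@H](OC(C)=O)CC[C@@]2(C)[C@@H]1C/C=C1/C(=O)OC[C@H]1OC(C)=O | intermediate
3 | 3,19-di-O-acetyl-14-deoxyandrographolide (α-substituted butenolide, C13=C14; ring centres as in 1) | C=C1CC[C@@H]2[C@](C)(COC(C)=O)[C@H](OC(C)=O)CC[C@@]2(C)[C@@H]1CCC1=CCOC1=O | intermediate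
4 | (7S)-3,19-di-O-acetyl-7-hydroxy-14-deoxyandrographolide (7-OH axial, trans to the C10 methyl, cis to H5 and H9) | C=C1[C@@H](O)C[C@@H]2[C@](C)(COC(C)=O)[C@H](OC(C)=O)CC[C@@]2(C)[C@@H]1CCC1=CCOC1=O | intermediate
5 | 3,19-di-O-acetyl-7-oxo-14-deoxyandrographolide (8(17)-en-7-one; ring centres as in 1) | C=C1C(=O)C[C@@H]2[C@](C)(COC(C)=O)[C@H](OC(C)=O)CC[C@@]2(C)[C@@H]1CCC1=CCOC1=O | intermediate
6 | (7R)-3,19-di-O-acetyl-7-hydroxy-14-deoxyandrographolide (7-OH equatorial, cis to the C10 methyl) | C=C1[C@H](O)C[C@@H]2[C@](C)(COC(C)=O)[C@H](OC(C)=O)CC[C@@]2(C)[C@@H]1CCC1=CCOC1=O | intermediate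
7 | (7R)-7-hydroxy-14-deoxyandrographolide: 3-{2-[(1S,3R,4aS,5R,6R,8aS)-3,6-dihydroxy-5-(hydroxymethyl)-5,8a-dimethyl-2-methylidenedecahydronaphthalen-1-yl]ethyl}furan-2(5H)-one | C=C1[C@H](O)C[C@@H]2[C@](C)(CO)[C@H](O)CC[C@@]2(C)[C@@H]1CCC1=CCOC1=O | target

## Step count and risks

Total step count: 4. Longest linear sequence: 4 (fully linear from 1).

**Step 3 (the proposed new electrochemical oxidation).** The risks are stalling at alcohol 4, competing loss of the C9 proton (giving a 9-oxygenated by-product), water capture of the seleniranium ion, and over-oxidation at C6. The fallback uses known chemistry and sets out from 3. Catalytic SeO2 (0.5 equiv) with t-BuOOH (3 equiv) in CH2Cl2 at room temperature (ene/[2,3] allylic hydroxylation) gives the axial 7S-hydroxy diacetate 4, now isolated. Dess–Martin periodinane with NaHCO3 in CH2Cl2 at 0 °C then oxidises this allylic alcohol to enone 5, where the route is rejoined. Any 7R epimer 6 formed alongside converges on the same ketone. This fallback makes no compound outside the list (F0).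

**Step 4 (one-pot Luche reduction and methanolysis).** The risks are γ-deprotonation or methoxide addition at the butenolide during base treatment, and a less than complete axial preference of the hydride. The fallback sets out from 5. Only the Luche reduction is run (NaBH4, CeCl3·7H2O, MeOH, –40 °C), and the 7R-hydroxy diacetate 6 is isolated by chromatography, which also removes any 7S epimer 4. Instead of transesterification, 6 is saponified with LiOH (5 equiv) in THF/H2O 3:1 at 0 °C → rt. This cleaves both acetates and opens the lactone to the ring-opened (Z)-γ-hydroxy acid F1, present as its lithium carboxylate. Acidification to pH 3 with 1 M HCl relactonises it spontaneously, because the Z geometry holds the hydroxyl and the carboxyl together, and the route comes back at target 7.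

**Step 2 (SN2′ hydride reduction).** The risks are over-reduction of the product butenolide by borohydride and partial loss of the 19-acetate. The fallback sets out from 2 and replaces hydride by electron transfer. SmI2 (2.2 equiv) in THF/MeOH at –78 °C reduces the alkylidene lactone by one electron, the 14-acetate is lost, and a second electron transfer followed by protonation at C12 (the more electron-rich terminus and the one that leads to the more stable endocyclic butenolide) gives 3. With no hydride present the α-alkyl butenolide and the acetates are not reduced at this temperature. The route comes back at 3, and this fallback makes no compound outside the list (F0).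

## Further compounds

F0 | step 3 | none | none
F1 | step 4 | ring-opened (Z)-γ-hydroxy acid of 7: (2Z)-2-{2-[(1S,3R,4aS,5R,6R,8aS)-3,6-dihydroxy-5-(hydroxymethyl)-5,8a-dimethyl-2-methylidenedecahydronaphthalen-1-yl]ethyl}-4-hydroxybut-2-enoic acid | C=C1[C@H](O)C[C@@H]2[C@](C)(CO)[C@H](O)CC[C@@]2(C)[C@@H]1CC/C(=C/CO)C(=O)O
F0 | step 2 | none | none
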